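The flavonol is cut in ring C at O1–C2, and the C3 oxygen is traded for iodine. This leads back to a diaryl ynone. In that ynone the future C2 carries ring B, whose 2'- and 4'-methoxy groups stabilise positive charge at C2. The future C3 adjoins the C4 carbonyl, and ring A is a symmetric pentaoxygenated aryl with two identical ortho methoxy groups. One exposure to ICl forms O1–C2, closes the pyranone, expels one methyl group and leaves C3–I for later oxygenation. The surviving ortho ether becomes 5-OMe, peri to C4=O, which a chelating Lewis acid removes last, along with both benzyl groups.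

Key step: step 11

Remark: flavone numbering (O1, C2 to C8a, C1' to C6') is also used for the open-chain precursors. The target has no stereocentre, and the propargylic alcohol of step 9 is made and used as the racemate.

Step 1
Reactants: 1 1,2,4,5-tetramethoxybenzene
Product: 4 2,3,5,6-tetramethoxyphenol, via aryllithium 2 (not isolated), via dimethyl arylboronate 3 (not isolated)
Conditions: n-BuLi (1.05 equiv), TMEDA, THF, 0 °C; B(OMe)3, -78 °C to rt; AcOH, 30% H2O2, 0 °C to rt
Reagents that add atoms: hydrogen peroxide, OO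
Why: Directed ortho-metalation, borylation and peroxide oxidation: each ring hydrogen of 1 lies between two methoxy groups and should be removed cleanly by one equivalent of n-BuLi, and the aryl group then migrates from boron to oxygen under H2O2 to give the phenol.

Step 2
Reactants: 4 2,3,5,6-tetramethoxyphenol
Product: 5 1-(benzyloxy)-2,3,5,6-tetramethoxybenzene
Conditions: BnBr, K2CO3, DMF, rt
Reagents that add atoms: benzyl bromide, BrCc1ccccc1
Why: Williamson ether synthesis: the phenoxide of 4 is the only nucleophilic site and is alkylated on oxygen by the reactive benzylic bromide.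

Step 3
Reactants: 5 1-(benzyloxy)-2,3,5,6-tetramethoxybenzene
Product: 6 1-(benzyloxy)-4-bromo-2,3,5,6-tetramethoxybenzene
Conditions: NBS (1.05 equiv), MeCN, 0 °C to rt, dark
Reagents that add atoms: N-bromosuccinimide, O=C1CCC(=O)N1Br
Why: Electrophilic aromatic bromination: the pentaalkoxy ring has one free position, ortho to two methoxy groups and para to the benzyloxy group, and in a polar solvent in the dark it should react far faster than the plain phenyl ring or the benzylic CH2.

Step 4
Reactants: 6 1-(benzyloxy)-4-bromo-2,3,5,6-tetramethoxybenzene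
Product: 8 4-(benzyloxy)-2,3,5,6-tetramethoxybenzaldehyde, via aryllithium 7 (not isolated)
Conditions: n-BuLi (1.05 equiv), THF, -78 °C; DMF, -78 °C to 0 °C; H2O
Reagents that add atoms: N,N-dimethylformamide, CN(C)C=O
Why: Bromine-lithium exchange followed by formylation with DMF: exchange at -78 °C outruns deprotonation of the benzylic OCH2, so the [1,2]-Wittig rearrangement that direct metalation of 5 would risk is avoided, and the aldehyde appears only on aqueous quench.

Step 5
Reactants: 9 2,4-dimethoxybenzaldehyde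
Product: 11 2,4-dimethoxyphenol, via aryl formate 10 (not isolated)
Conditions: mCPBA, CH2Cl2, 0 °C to rt; aq NaHCO3 wash; K2CO3 (cat.), MeOH, rt
Reagents that add atoms: 3-chloroperoxybenzoic acid, OOC(=O)c1cccc(Cl)c1
Why: Baeyer-Villiger oxidation of Dakin type: the electron-rich aryl group migrates to oxygen in preference to hydride, and the aryl formate is transesterified by methanol under mild base.

Step 6
Reactants: 11 2,4-dimethoxyphenol
Product: 12 1-(benzyloxy)-2,4-dimethoxybenzene
Conditions: BnBr, K2CO3, DMF, rt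
Reagents that add atoms: benzyl bromide, BrCc1ccccc1
Why: Williamson ether synthesis on the single phenolic oxygen, done promptly because the free electron-rich phenol is sensitive to air.

Step 7
Reactants: 12 1-(benzyloxy)-2,4-dimethoxybenzene
Product: 14 5-(benzyloxy)-2,4-dimethoxybenzaldehyde, via iminium chloride 13 (not isolated)
Conditions: POCl3, DMF, 0 °C to 70 °C; ice-water
Reagents that add atoms: N,N-dimethylformamide, CN(C)C=O; water, O
Why: Vilsmeier-Haack formylation: C5 of 12 is para to the 2-methoxy and ortho to the 4-methoxy group and is the most activated open position (C3 is flanked by two ethers, C6 is activated only by the benzyloxy group), the same regiochemistry as in the formylation of 1,2,4-trimethoxybenzene.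

Step 8
Reactants: 14 5-(benzyloxy)-2,4-dimethoxybenzaldehyde
Product: 15 1-(benzyloxy)-5-ethynyl-2,4-dimethoxybenzene
Conditions: dimethyl (1-diazo-2-oxopropyl)phosphonate, K2CO3, MeOH/THF, rt
Reagents that add atoms: dimethyl (1-diazo-2-oxopropyl)phosphonate, COP(=O)(OC)C(=[N+]=[N-])C(C)=O
Why: Seyferth-Gilbert homologation in the Ohira-Bestmann version: methanolysis frees the diazomethylphosphonate anion, which olefinates the non-enolisable aldehyde, and loss of N2 with a 1,2-hydrogen shift gives the terminal alkyne under conditions that leave all ethers intact.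

Step 9
Reactants: 15 1-(benzyloxy)-5-ethynyl-2,4-dimethoxybenzene; 8 4-(benzyloxy)-2,3,5,6-tetramethoxybenzaldehyde
Product: 17 racemic 1-[4-(benzyloxy)-2,3,5,6-tetramethoxyphenyl]-3-[5-(benzyloxy)-2,4-dimethoxyphenyl]prop-2-yn-1-ol, via lithium acetylide 16 (not isolated)
Conditions: 15, n-BuLi (1.0 equiv), THF, -78 °C; then 8, -78 °C to 0 °C; H2O
Reagents that add atoms: none
Why: 1,2-Addition of a lithium acetylide to an aldehyde: the alkyne C-H is by far the most acidic site of 15, the slim nucleophile reaches the di-ortho-substituted non-enolisable aldehyde, and the carbinol centre forms without control (racemic) because step 10 erases it.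

Step 10
Reactants: 17 racemic 1-[4-(benzyloxy)-2,3,5,6-tetramethoxyphenyl]-3-[5-(benzyloxy)-2,4-dimethoxyphenyl]prop-2-yn-1-ol
Product: 18 1-[4-(benzyloxy)-2,3,5,6-tetramethoxyphenyl]-3-[5-(benzyloxy)-2,4-dimethoxyphenyl]prop-2-yn-1-one
Conditions: MnO2 (activated, excess), CH2Cl2, rt
Reagents that add atoms: none
Why: MnO2 oxidation of an alcohol that is both benzylic and propargylic: the doubly activated carbinol is oxidised under neutral heterogeneous conditions, which avoids acid-induced ionisation of this electron-rich alcohol.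

Step 11
Reactants: 18 1-[4-(benzyloxy)-2,3,5,6-tetramethoxyphenyl]-3-[5-(benzyloxy)-2,4-dimethoxyphenyl]prop-2-yn-1-one; 19 iodine monochloride
Product: 21 7-(benzyloxy)-2-[5-(benzyloxy)-2,4-dimethoxyphenyl]-3-iodo-5,6,8-trimethoxy-4H-chromen-4-one, via methyloxonium chloride 20 (not isolated)
Conditions: ICl (1.1 equiv), CH2Cl2, -78 °C, dark; aq Na2S2O3
Reagents that add atoms: iodine monochloride, ClI
Why: Transfer of I+ from ICl to the triple bond of 18 develops positive charge at C2, where it is shared with the 2'- and 4'-methoxy groups of ring B (ortho and para to C1'), and not at C3, which is destabilised by the adjacent C4 carbonyl. An ortho methoxy oxygen of ring A attacks C2 anti to iodine in a 6-endo-dig closure that forms O1-C2 and ring C, and chloride then removes the methyl group of 20 by SN2 attack, giving MeCl and the aromatic 3-iodopyranone 21. The closest known reaction is the ICl-induced cyclisation of 2-methoxyaryl alkynones to 3-iodochromones and 3-iodoflavones. No stereocentre is created. Three selectivities are needed: the two ortho ethers of ring A are related by the mirror plane through C1 and C4 of that ring, so either one gives 21; the 5-endo-dig closure by the 2'-methoxy oxygen to a 2-aroyl-3-iodobenzofuran would require attack at C3, the carbon without positive character; and ring iodination is held back because ring A has no free position, ring B is deactivated by the ynone with C3' shielded by two ethers, and only a slight excess of ICl is used at -78 °C.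

Step 12
Reactants: 21 7-(benzyloxy)-2-[5-(benzyloxy)-2,4-dimethoxyphenyl]-3-iodo-5,6,8-trimethoxy-4H-chromen-4-one
Product: 24 7-(benzyloxy)-2-[5-(benzyloxy)-2,4-dimethoxyphenyl]-3-hydroxy-5,6,8-trimethoxy-4H-chromen-4-one, via 3-magnesioflavone 22 (not isolated), via flavone-3-boronate 23 (not isolated)
Conditions: i-PrMgCl·LiCl (1.1 equiv), THF, -40 °C; B(OMe)3, -40 °C to 0 °C; AcOH, 30% H2O2, 0 °C to rt
Reagents that add atoms: hydrogen peroxide, OO
Why: Iodine-magnesium exchange, borylation and oxidation: the sp2 C3-I bond next to the carbonyl should exchange within minutes at low temperature, faster than the reagent adds to the vinylogous ester carbonyl, and 3-metalated flavones are known to be trapped by B(OMe)3 and oxidised by H2O2/AcOH to flavonols.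

Step 13
Reactants: 24 7-(benzyloxy)-2-[5-(benzyloxy)-2,4-dimethoxyphenyl]-3-hydroxy-5,6,8-trimethoxy-4H-chromen-4-one
Product: 25 7-(benzyloxy)-2-[5-(benzyloxy)-2,4-dimethoxyphenyl]-3,5,6,8-tetramethoxy-4H-chromen-4-one
Conditions: MeI, K2CO3, acetone, reflux
Reagents that add atoms: iodomethane, CI
Why: Williamson O-methylation: the 3-hydroxy group is the only free hydroxy group of 24 and its anion is methylated on oxygen.

Step 14
Reactants: 25 7-(benzyloxy)-2-[5-(benzyloxy)-2,4-dimethoxyphenyl]-3,5,6,8-tetramethoxy-4H-chromen-4-one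
Product: 26 5,7-dihydroxy-2-(5-hydroxy-2,4-dimethoxyphenyl)-3,6,8-trimethoxy-4H-chromen-4-one (target)
Conditions: BCl3 (6 equiv), pentamethylbenzene (6 equiv), CH2Cl2, -78 °C to 0 °C; H2O
Reagents that add atoms: none
Why: Lewis-acid ether cleavage with BCl3 and a cation scavenger: both aryl benzyl ethers are cleaved at -78 °C while pentamethylbenzene captures the benzyl cation, on warming to 0 °C only the 5-methoxy group, whose oxygen binds boron together with the C4 carbonyl oxygen, should lose its methyl group to chloride, and a ring opening and reclosure of Wessely-Moser type would be degenerate for the 5-OH/6-OMe/7-OH/8-OMe pattern.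

Compound list
1 | 1,2,4,5-tetramethoxybenzene | COc1cc(OC)c(OC)cc1OC | starting material
2 | (2,3,5,6-tetramethoxyphenyl)lithium | [Li]c1c(OC)c(OC)cc(OC)c1OC | intermediate
3 | dimethyl (2,3,5,6-tetramethoxyphenyl)boronate | COB(OC)c1c(OC)c(OC)cc(OC)c1OC | intermediate
4 | 2,3,5,6-tetramethoxyphenol | COc1cc(OC)c(OC)c(O)c1OC | intermediate
5 | 1-(benzyloxy)-2,3,5,6-tetramethoxybenzene | COc1cc(OC)c(OC)c(OCc2ccccc2)c1OC | intermediate
6 | 1-(benzyloxy)-4-bromo-2,3,5,6-tetramethoxybenzene | COc1c(Br)c(OC)c(OC)c(OCc2ccccc2)c1OC | intermediate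
7 | [4-(benzyloxy)-2,3,5,6-tetramethoxyphenyl]lithium | [Li]c1c(OC)c(OC)c(OCc2ccccc2)c(OC)c1OC | intermediate
8 | 4-(benzyloxy)-2,3,5,6-tetramethoxybenzaldehyde | COc1c(OC)c(C=O)c(OC)c(OC)c1OCc1ccccc1 | intermediate
9 | 2,4-dimethoxybenzaldehyde | COc1ccc(C=O)c(OC)c1 | starting material
10 | 2,4-dimethoxyphenyl formate | COc1ccc(OC=O)c(OC)c1 | intermediate
11 | 2,4-dimethoxyphenol | COc1ccc(O)c(OC)c1 | intermediate
12 | 1-(benzyloxy)-2,4-dimethoxybenzene | COc1ccc(OCc2ccccc2)c(OC)c1 | intermediate
13 | N-[5-(benzyloxy)-2,4-dimethoxybenzylidene]-N-methylmethanaminium chloride | COc1cc(OC)c(C=[N+](C)C)cc1OCc1ccccc1.[Cl-] | intermediate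
14 | 5-(benzyloxy)-2,4-dimethoxybenzaldehyde | COc1cc(OC)c(C=O)cc1OCc1ccccc1 | intermediate
15 | 1-(benzyloxy)-5-ethynyl-2,4-dimethoxybenzene | COc1cc(OC)c(C#C)cc1OCc1ccccc1 | intermediate
16 | {[5-(benzyloxy)-2,4-dimethoxyphenyl]ethynyl}lithium | COc1cc(OC)c(C#C[Li])cc1OCc1ccccc1 | intermediate
17 | racemic 1-[4-(benzyloxy)-2,3,5,6-tetramethoxyphenyl]-3-[5-(benzyloxy)-2,4-dimethoxyphenyl]prop-2-yn-1-ol | COc1c(OC)c(C(O)C#Cc2cc(OCc3ccccc3)c(OC)cc2OC)c(OC)c(OC)c1OCc1ccccc1 | intermediate
18 | 1-[4-(benzyloxy)-2,3,5,6-tetramethoxyphenyl]-3-[5-(benzyloxy)-2,4-dimethoxyphenyl]prop-2-yn-1-one | COc1c(OC)c(C(=O)C#Cc2cc(OCc3ccccc3)c(OC)cc2OC)c(OC)c(OC)c1OCc1ccccc1 | intermediate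
19 | iodine monochloride | ClI | starting material
20 | 7-(benzyloxy)-2-[5-(benzyloxy)-2,4-dimethoxyphenyl]-3-iodo-5,6,8-trimethoxy-1-methyl-4-oxo-4H-chromen-1-ium chloride | COc1cc(OC)c(C2=C(I)C(=O)c3c(OC)c(OC)c(OCc4ccccc4)c(OC)c3[O+]2C)cc1OCc1ccccc1.[Cl-] | intermediate
21 | 7-(benzyloxy)-2-[5-(benzyloxy)-2,4-dimethoxyphenyl]-3-iodo-5,6,8-trimethoxy-4H-chromen-4-one | COc1cc(OC)c(-c2oc3c(OC)c(OCc4ccccc4)c(OC)c(OC)c3c(=O)c2I)cc1OCc1ccccc1 | intermediate
22 | {7-(benzyloxy)-2-[5-(benzyloxy)-2,4-dimethoxyphenyl]-5,6,8-trimethoxy-4-oxo-4H-chromen-3-yl}magnesium chloride | COc1cc(OC)c(-c2oc3c(OC)c(OCc4ccccc4)c(OC)c(OC)c3c(=O)c2[Mg]Cl)cc1OCc1ccccc1 | intermediate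
23 | dimethyl {7-(benzyloxy)-2-[5-(benzyloxy)-2,4-dimethoxyphenyl]-5,6,8-trimethoxy-4-oxo-4H-chromen-3-yl}boronate | COc1cc(OC)c(-c2oc3c(OC)c(OCc4ccccc4)c(OC)c(OC)c3c(=O)c2B(OC)OC)cc1OCc1ccccc1 | intermediate
24 | 7-(benzyloxy)-2-[5-(benzyloxy)-2,4-dimethoxyphenyl]-3-hydroxy-5,6,8-trimethoxy-4H-chromen-4-one | COc1cc(OC)c(-c2oc3c(OC)c(OCc4ccccc4)c(OC)c(OC)c3c(=O)c2O)cc1OCc1ccccc1 | intermediate
25 | 7-(benzyloxy)-2-[5-(benzyloxy)-2,4-dimethoxyphenyl]-3,5,6,8-tetramethoxy-4H-chromen-4-one | COc1cc(OC)c(-c2oc3c(OC)c(OCc4ccccc4)c(OC)c(OC)c3c(=O)c2OC)cc1OCc1ccccc1 | intermediate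
26 | 5,7-dihydroxy-2-(5-hydroxy-2,4-dimethoxyphenyl)-3,6,8-trimethoxy-4H-chromen-4-one (CNP0156395.0) | COc1cc(OC)c(-c2oc3c(OC)c(O)c(OC)c(O)c3c(=O)c2OC)cc1O | target

Total step count: 14. Longest linear sequence: 10 steps (steps 1 to 4 or steps 5 to 8, followed by steps 9 to 14).

Steps most likely to fail

Step 11. Three processes could erode the step: ring closure through the 2'-methoxy oxygen of ring B, plain addition of iodine and chlorine across the triple bond without closure, and iodination of ring B. The fallback separates ring closure from functionalisation of C3 and uses no electrophilic iodine.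
- It sets out from 18. BCl3 (1.0 equiv, CH2Cl2, -78 °C) should cleave one of the two ketone-chelated ortho methyl ethers and leave the unchelated benzyl ethers, giving 1-[4-(benzyloxy)-2-hydroxy-3,5,6-trimethoxyphenyl]-3-[5-(benzyloxy)-2,4-dimethoxyphenyl]prop-2-yn-1-one F1.
- K2CO3 in acetone should then add the phenoxide to C2 in a 6-endo-dig oxa-Michael closure, giving 7-(benzyloxy)-2-[5-(benzyloxy)-2,4-dimethoxyphenyl]-5,6,8-trimethoxy-4H-chromen-4-one F2.
- LDA (THF, -78 °C) removes the C3 hydrogen, the known site of flavone lithiation, giving {7-(benzyloxy)-2-[5-(benzyloxy)-2,4-dimethoxyphenyl]-5,6,8-trimethoxy-4-oxo-4H-chromen-3-yl}lithium F3.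
- B(OMe)3 followed by AcOH converts F3 into boronate 23, where the route is rejoined for the peroxide oxidation to 24.

Step 14. Dealkylation may go too far, with loss of the 3-, 6- or 4'-methyl groups assisted by neighbouring boron aryloxides, or ring B may be C-benzylated. The fallback uses two orthogonal cleavages.
- It sets out from 25. AlCl3 in MeCN (rt to 60 °C) performs a chelation-controlled demethylation at C5 only, giving 7-(benzyloxy)-2-[5-(benzyloxy)-2,4-dimethoxyphenyl]-5-hydroxy-3,6,8-trimethoxy-4H-chromen-4-one F5. Any benzyl loss at this stage is harmless.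
- Hydrogenolysis (H2, 10% Pd/C, EtOAc/MeOH, rt) then removes both benzyl groups and returns to the route at 26.

Step 12. The Grignard reagent may attack the pyranone at C4 or C2, or 22 may be protonated before it meets the borate, which amounts to net loss of iodine. The fallback replaces the polar organometallic by a cross-coupling.
- It sets out from 21. Miyaura borylation (B2pin2, PdCl2(dppf), KOAc, dioxane, 80 °C) should give 7-(benzyloxy)-2-[5-(benzyloxy)-2,4-dimethoxyphenyl]-5,6,8-trimethoxy-3-(4,4,5,5-tetramethyl-1,3,2-dioxaborolan-2-yl)-4H-chromen-4-one F4.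
- Oxidation with NaBO3·4H2O (THF/H2O, rt) returns to the route at 24.

Further compounds
F1 | step 11 | 1-[4-(benzyloxy)-2-hydroxy-3,5,6-trimethoxyphenyl]-3-[5-(benzyloxy)-2,4-dimethoxyphenyl]prop-2-yn-1-one | COc1c(O)c(C(=O)C#Cc2cc(OCc3ccccc3)c(OC)cc2OC)c(OC)c(OC)c1OCc1ccccc1
F2 | step 11 | 7-(benzyloxy)-2-[5-(benzyloxy)-2,4-dimethoxyphenyl]-5,6,8-trimethoxy-4H-chromen-4-one | COc1cc(OC)c(-c2cc(=O)c3c(OC)c(OC)c(OCc4ccccc4)c(OC)c3o2)cc1OCc1ccccc1
F3 | step 11 | {7-(benzyloxy)-2-[5-(benzyloxy)-2,4-dimethoxyphenyl]-5,6,8-trimethoxy-4-oxo-4H-chromen-3-yl}lithium | COc1cc(OC)c(-c2oc3c(OC)c(OCc4ccccc4)c(OC)c(OC)c3c(=O)c2[Li])cc1OCc1ccccc1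
F4 | step 12 | 7-(benzyloxy)-2-[5-(benzyloxy)-2,4-dimethoxyphenyl]-5,6,8-trimethoxy-3-(4,4,5,5-tetramethyl-1,3,2-dioxaborolan-2-yl)-4H-chromen-4-one | COc1cc(OC)c(-c2oc3c(OC)c(OCc4ccccc4)c(OC)c(OC)c3c(=O)c2B5OC(C)(C)C(C)(C)O5)cc1OCc1ccccc1
F5 | step 14 | 7-(benzyloxy)-2-[5-(benzyloxy)-2,4-dimethoxyphenyl]-5-hydroxy-3,6,8-trimethoxy-4H-chromen-4-one | COc1cc(OC)c(-c2oc3c(OC)c(OCc4ccccc4)c(OC)c(O)c3c(=O)c2OC)cc1OCc1ccccc1
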